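**Plan**
- Retrosynthesis: the 5-OH is traced to a 5-methyl ether (cleaved last, directed by the C4 ketone), the C4 ketone to a C4 methyl ether, and ring C is then cut across C3–C4 and O1–C2.
- Enabling feature: O1–C8a=C4a–C4 of ring C is the heterodiene of a C4-methoxy ortho-quinone methide, and C2=C3 carrying ring B is the alkene of 3,4-dimethoxystyrene.
- The heterodiene is stored as the dimethyl acetal of 2-hydroxy-4,5,6-trimethoxybenzaldehyde, itself cut at C4a–C4 back to symmetric 3,4,5-trimethoxyphenol (ring A).
- Forward: formylation and acetalisation of ring A, one (4+2) addition that brings in ring B and closes ring C, then C4 ether → carbinol → ketone and 5-O-demethylation.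
- Stereochemistry: C2 (S) is set in the cycloaddition by a confined chiral Brønsted acid that fixes the attacked face of C4 and relays it cis to C2; C4 is erased on oxidation and C2 is not touched afterwards.

Key step: step 3

Assumption: the sense of induction of the confined acid cannot be predicted for this substrate pair; the enantiomer that gives the 2S series, as established by the first run, is used in step 3.

**Step 1**
Reactants: 1 3,4,5-trimethoxyphenol
Product: 2 2-hydroxy-4,5,6-trimethoxybenzaldehyde
Conditions: MgCl2, Et3N, (CH2O)n, MeCN, reflux; then 1 M HCl
Reagents that add atoms: paraformaldehyde (as formaldehyde), C=O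
Why: Magnesium-mediated ortho-formylation of a phenol, in which the magnesium phenoxide delivers formaldehyde to the ortho carbon and a second formaldehyde oxidises the benzylic alkoxide to the aldehyde; the two ortho positions of the symmetric phenol are equivalent, so a single regioisomer should form.

**Step 2**
Reactants: 2 2-hydroxy-4,5,6-trimethoxybenzaldehyde; 3 trimethyl orthoformate
Product: 4 2-(dimethoxymethyl)-3,4,5-trimethoxyphenol
Conditions: HC(OMe)3 (neat, excess), sulfonic acid resin Amberlyst 15 (cat.), 23 °C; filter through K2CO3, evaporate, use crude at once
Reagents that add atoms: none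
Why: Acid-catalysed acetalisation driven by the orthoformate as methoxy donor and water scavenger; the solid acid is filtered off so that no achiral acid reaches step 3, and the labile phenolic acetal is not chromatographed.

**Step 3**
Reactants: 4 2-(dimethoxymethyl)-3,4,5-trimethoxyphenol; 5 3,4-dimethoxystyrene
Product: 7 (2S,4S)-2-(3,4-dimethoxyphenyl)-4,5,6,7-tetramethoxychromane, via methoxy ortho-quinone methide 6 (not isolated)
Conditions: C2-symmetric imidodiphosphoric acid HN[P(=O)(O2C20H10Ar2)]2 (each O2C20H10Ar2 a 3,3'-diaryl-1,1'-binaphthalene-2,2'-diolate, Ar = 2,4,6-triethylphenyl; 5 mol % of the antipode that gives 7), 5 (2 equiv, freed of stabiliser), 5 Å molecular sieves, toluene, −40 °C; Et3N quench; chromatography on Et3N-deactivated silica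
Reagents that add atoms: none
Why: Proposed new method: the acid removes methanol from 4 to give the O-methyl oxocarbenium, that is protonated methoxy ortho-quinone methide 6, held as a hydrogen-bonded contact ion pair with the imidodiphosphate, after which the CH2 terminus of 5 bonds to C4 and the phenolic oxygen captures the developing C2 benzylic cation in an asynchronous inverse-demand hetero-Diels–Alder (4+2) addition. The closest known reaction types are the achiral acid-promoted three-component union of salicylaldehydes, orthoformates and styrenes to 2,4-cis-4-alkoxyflavans and the confined chiral acid-catalysed intramolecular (4+2) addition of O-alkyl ortho-quinone methides generated from salicylaldehydes and alcohols; the intermolecular enantioselective case is the extension proposed here. Ring C closes in the cycloaddition itself, C3–C4 forming first and O1–C2 second through a chair-like six-membered transition state. The chiral anion is meant to shield one face of C4 of the bound heterodiene, and the endo, chair-like closure places the aryl group cis to the C4 methoxyl, so that 4S control is relayed to 2S. The step needs regioselectivity (aryl at C2), secured by the polarity match between electrophilic C4 and the styrene terminus whose cation is stabilised by the para methoxyl, and chemoselectivity for acetal ionisation over styrene protonation, secured by the three donor oxygens ortho and para to the acetal carbon. Cold, weakly acidic, methanol-scavenging conditions are chosen so that the benzylic C2–O1 bond of 7 is not re-ionised.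

**Step 4**
Reactants: 7 (2S,4S)-2-(3,4-dimethoxyphenyl)-4,5,6,7-tetramethoxychromane
Product: 8 (2S)-2-(3,4-dimethoxyphenyl)-5,6,7-trimethoxychroman-4-ol (C4 epimer mixture)
Conditions: 0.1 M aq HCl–THF (1:4), 0 → 23 °C
Reagents that add atoms: water, O
Why: SN1 solvolysis of a benzylic methyl ether, in which C4, flanked ortho and para by O1, 5-OMe and 7-OMe, should ionise in dilute acid far more readily than C2 and be captured by the excess water; either C4 epimer is acceptable because the centre is oxidised next.

**Step 5**
Reactants: 8 (2S)-2-(3,4-dimethoxyphenyl)-5,6,7-trimethoxychroman-4-ol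
Product: 9 (2S)-2-(3,4-dimethoxyphenyl)-5,6,7-trimethoxychroman-4-one
Conditions: Dess–Martin periodinane, pyridine, CH2Cl2, 0 → 23 °C
Reagents that add atoms: none
Why: Dess–Martin oxidation of a secondary benzylic alcohol under pyridine-buffered, non-aqueous conditions, which should avoid both ionisation of the carbinol and base-induced ring opening of the flavanone, so C2 is left unchanged.

**Step 6**
Reactants: 9 (2S)-2-(3,4-dimethoxyphenyl)-5,6,7-trimethoxychroman-4-one
Product: 10 (2S)-2-(3,4-dimethoxyphenyl)-5-hydroxy-6,7-dimethoxychroman-4-one
Conditions: BCl3 (1.2 equiv), CH2Cl2, −78 → 0 °C; then H2O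
Reagents that add atoms: none
Why: Chelation-controlled aryl methyl ether cleavage, in which boron bridges the C4 carbonyl and the peri 5-methoxy oxygen so that chloride dealkylates only that methyl group; near-stoichiometric reagent and low temperature should spare the 6-, 7-, 3'- and 4'-methyl ethers and the C2 centre.

**Compound list**
1 | 3,4,5-trimethoxyphenol | COc1cc(O)cc(OC)c1OC | starting material
2 | 2-hydroxy-4,5,6-trimethoxybenzaldehyde | COc1cc(O)c(C=O)c(OC)c1OC | intermediate
3 | trimethyl orthoformate | COC(OC)OC | starting material
4 | 2-(dimethoxymethyl)-3,4,5-trimethoxyphenol | COc1cc(O)c(C(OC)OC)c(OC)c1OC | intermediate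
5 | 3,4-dimethoxystyrene (4-ethenyl-1,2-dimethoxybenzene) | COc1ccc(C=C)cc1OC | starting material
6 | 3,4,5-trimethoxy-6-(methoxymethylidene)cyclohexa-2,4-dien-1-one (methoxy ortho-quinone methide, reacting as its protonated ion pair; not isolated) | COC=C1C(=O)C=C(OC)C(OC)=C1OC | intermediate
7 | (2S,4S)-2-(3,4-dimethoxyphenyl)-4,5,6,7-tetramethoxychromane (2,4-cis) | COc1ccc([C@@H]2C[C@H](OC)c3c(OC)c(OC)c(OC)cc3O2)cc1OC | intermediate
8 | (2S)-2-(3,4-dimethoxyphenyl)-5,6,7-trimethoxychroman-4-ol (C4 epimer mixture) | COc1ccc([C@@H]2CC(O)c3c(OC)c(OC)c(OC)cc3O2)cc1OC | intermediate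
9 | (2S)-2-(3,4-dimethoxyphenyl)-5,6,7-trimethoxychroman-4-one | COc1ccc([C@@H]2CC(=O)c3c(OC)c(OC)c(OC)cc3O2)cc1OC | intermediate
10 | (2S)-2-(3,4-dimethoxyphenyl)-5-hydroxy-6,7-dimethoxychroman-4-one | COc1ccc([C@@H]2CC(=O)c3c(cc(OC)c(OC)c3O)O2)cc1OC | target

**Totals**
Total step count: 6. Longest linear sequence: 6 steps (1 → 10).

**Steps most likely to fail**

Step 3. The ion pair may be too loose to control the face of C–C bond formation, and the cis relay may be lost if the C2 benzylic cation lives long enough to rotate before closure. A trans isomer formed on the same C4 face carries 2R, so only the cis isomer should be taken forward and its enantiomeric purity checked. The acid may also start oligomerisation of the electron-rich styrene, or re-ionise the C2–O1 bond of the product. The fallback gives up the cycloaddition and uses known chemistry; it sets out from 1 and rejoins the route at 9. Friedel–Crafts acylation of 1 (AcOH, BF3·OEt2, 80 °C) should give 1-(6-hydroxy-2,3,4-trimethoxyphenyl)ethan-1-one F1. Condensation with N,N-dimethylformamide dimethyl acetal should give the enaminone (E)-3-(dimethylamino)-1-(6-hydroxy-2,3,4-trimethoxyphenyl)prop-2-en-1-one F2. Acid (HCl, CH2Cl2) should then close it, with loss of dimethylamine, to 5,6,7-trimethoxy-4H-chromen-4-one F3. Enantioselective conjugate addition of 3,4-dimethoxyphenylboronic acid to F3 (Pd(OCOCF3)2, 4-tert-butyl-2-(pyridin-2-yl)-4,5-dihydrooxazole in the antipode that delivers 2S, NH4PF6, water, 1,2-dichloroethane, 60 °C) should give 9, which continues with step 6.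

Step 4. The C4 cation may lose a proton to the flav-3-ene, may be captured by the nucleophilic C8 position of a second molecule (oligomerisation), or prolonged acid exposure may begin to ionise C2–O1. The fallback replaces solvolysis by oxidation; it sets out from 7 and rejoins at 9, bypassing 8 and step 5. 2,3-Dichloro-5,6-dicyano-1,4-benzoquinone in CH2Cl2–pH 7 buffer at 0 °C should abstract the C4 hydride, which is activated by the methoxyl and the donor-rich ring A. Water should capture the oxocarbenium as the hemiketal (2S)-2-(3,4-dimethoxyphenyl)-4,5,6,7-tetramethoxychroman-4-ol F4, which collapses to 9 with loss of methanol.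

Step 2. The free-phenol acetal may ionise prematurely and the resulting quinone methide condense with itself, the acetal may revert to the aldehyde on handling, or the hydrogen-bonded, donor-deactivated aldehyde may convert incompletely. The fallback masks the phenol during acetalisation and unmasks it under base; it sets out from 2 and rejoins at 4. Acetylation (Ac2O, pyridine) should give 2-formyl-3,4,5-trimethoxyphenyl acetate F5. Acetalisation as in step 2 should give the stable 2-(dimethoxymethyl)-3,4,5-trimethoxyphenyl acetate F6, which can be purified. Methanolysis (K2CO3, MeOH, 0 °C; pH 7 buffer) should release 4 without exposure to acid.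

**Further compounds**
F1 | step 3 | 1-(6-hydroxy-2,3,4-trimethoxyphenyl)ethan-1-one | CC(=O)c1c(O)cc(OC)c(OC)c1OC
F2 | step 3 | (E)-3-(dimethylamino)-1-(6-hydroxy-2,3,4-trimethoxyphenyl)prop-2-en-1-one | CN(C)/C=C/C(=O)c1c(O)cc(OC)c(OC)c1OC
F3 | step 3 | 5,6,7-trimethoxy-4H-chromen-4-one | COc1cc2occc(=O)c2c(OC)c1OC
F4 | step 4 | (2S)-2-(3,4-dimethoxyphenyl)-4,5,6,7-tetramethoxychroman-4-ol | COc1ccc([C@@H]2CC(O)(OC)c3c(OC)c(OC)c(OC)cc3O2)cc1OC
F5 | step 2 | 2-formyl-3,4,5-trimethoxyphenyl acetate | CC(=O)Oc1cc(OC)c(OC)c(OC)c1C=O
F6 | step 2 | 2-(dimethoxymethyl)-3,4,5-trimethoxyphenyl acetate | CC(=O)Oc1cc(OC)c(OC)c(OC)c1C(OC)OC
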